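The easy step is the first slope of target: the cedar run reads 13.4% after 8.00 min and the ash run 8.5% after 5.00 min, so target rises at nearly the same pace, although ash holds more solid reagent than cedar.

| setting | cedar | ash | Wednesday's | Friday's |
|---|---|---|---|---|
| substrate | 0.80 M | 0.80 M | 0.80 M | 0.80 M |
| solid reagent | 0.72 equiv | 1.2 equiv | 1.00 equiv | 0.500 equiv |
| remark | run made earlier | run made earlier |  |  |
| time |  |  | 1.0 h | 0.30 h |

| run | time / min | target / % |
|---|---|---|
| cedar | 3.00 | 5.6 |
| cedar | 8.00 | 13.4 |
| cedar | 20.0 | 27.6 |
| cedar | 40.0 | 42.6 |
| ash | 5.00 | 8.5 |
| ash | 15.0 | 22.5 |
| ash | 25.0 | 32.1 |
| ash | 40.0 | 41.1 |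

(scatter of a reading: 0.5 percentage points)

- solid, in amounts per volume of the solution: solid reagent
- what was read earlier has a scatter of 0.5 percentage points, one standard deviation
- on the list of suspects stand: substrate -> side product A; substrate -> target; partner + intermediate A <-> intermediate C; solid reagent <-> partner; intermediate B -> decomposed reagent; substrate <-> intermediate A; intermediate A -> side product B; intermediate A <-> intermediate B
- at the start none of the solid reagent is in solution

- which one finishes higher in amount of target, in percent of the substrate charged ("neither" within 2 percentage points) (Wednesday's / Friday's / neither)
- amount of target at the end, in percent of the substrate charged, Wednesday's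
- amount of target at the end, in percent of the substrate charged, Friday's

Both slopes sink later, so I set the rate of rise of target against the target already there, and time drops out. Between an early stretch and the last stretch of each run, I read the fall of rate per unit of target as a closing constant, and I extend the line to zero rate. Cedar gives 0.0326 /min and 58.1%; ash gives 0.0340 /min and 54.2%. I take one line through both, with constant 0.0333 /min and the mean 56.2%, the ceiling: the target at which the rate reaches zero, an overall selectivity for target. Holding that line at 0.500 equiv, below the cedar charge, is my assumption.

On this line, target in Wednesday's and in Friday's starts by gaining a fraction 0.0187 /min of the charge. On the same line, the gap to the ceiling stands after 20.8 min at half of its start. At the stop, the line leaves Friday's 54.9% of that gap and Wednesday's 13.6%. My reckoning therefore gives 48.6% for Wednesday's and 25.3% for Friday's.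

The forecast names Wednesday's, with 49.3% against 25.5%, holding that “the amount of solid barely matters early on”.

The flask gives 49.0% for Wednesday's, higher than the 25.7% for Friday's, so Wednesday's finishes higher, and my two figures lie 0.40 percentage points and 0.40 points below these.

    substrate → side product A (k = 0.00784 /min)
    substrate → target (k = 0.0191 /min)
    partner + intermediate A ⇌ intermediate C (K = 48.0 /M, k = 0.00118 /M/min)
    solid reagent ⇌ partner, rate k4*(cs4 - [partner]) while solid is left; crystals form when [partner] > cs4 (solubility = 0.340 M, k = 0.0422 /min)
    intermediate B → decomposed reagent (k = 0.0341 /min)
    substrate ⇌ intermediate A (K = 1.70, k = 0.00731 /min)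
    intermediate A → side product B (k = 0.0361 /min)
    intermediate A ⇌ intermediate B (K = 1.00, k = 0.0175 /min)

By my read ceiling, Wednesday's has 7.2 points still to come at its stop, and left until 10.0 h that flask stands at 56.8%. The neighbouring flask is Wednesday's stopped at 25 min: the same ceiling and constant give 31.8%, and it stands at 32.2%, with 42.8% of the substrate left.

(The readings were generated by integration for an exercise, and the scatter is random.)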